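## Retrosynthetic overview

- Ring locants used in the text: C1 = C(CH2OH), C2 = its alkene CH, C3 = CH2, C4 = stereocentre, C5 and C6 = CH2, C7(CH3)=C8 (E), C9, C10, C11(CH3)=C12 (Z), C13, C14.
- Key disconnection: the ring bond C5–C6 is opened by a retro-Ireland–Claisen shift to a 14-membered macrolactone. Its carbonyl carbon is a temporary carboxyl on C5, and its alkoxy carbon is C8, bearing an exocyclic isopropenyl group (C7, C6, CH3).
- Enabling feature: C6 is the allylic CH2 of the E-trisubstituted ring alkene C7(CH3)=C8 and C5 is its neighbour, so C5–C6–C7=C8 is the γ,δ-unsaturated acid retron once CO2H sits on C5. The 14-membered ring lets a lactone of the same ring size hold the chair transition state.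
- Ring order: the lactone ring is made first (C–O bond), then traded for the carbocycle (C5–C6) in the key step. The carboxyl is then removed and the alcohol released.
- Seco acid from three pieces: a Z-alkenyl piece (carbocupration of propyne), a δ-lactone carrying C4 and the side chain (asymmetric conjugate addition), and isopropenylmagnesium bromide. The pieces are joined by olefination at C1=C2.

Key step: step 16

Remark (assumption on the chemistry): the (R)-BINAP ligand in step 7 is chosen on the established sense of induction of BINAP–rhodium alkenyl transfer to six-membered cyclic acceptors. The carbinol centre at C8 in 24–26 is left uncontrolled on purpose, because step 16 destroys it.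

## Route

Step 1
Reactants: 1 [2-(1,3-dioxolan-2-yl)ethyl]magnesium bromide (THF solution); 2 propyne; 3 oxirane
Product: 6 (3Z)-6-(1,3-dioxolan-2-yl)-4-methylhex-3-en-1-ol, via alkylcopper reagent 4 (not isolated), via Z-alkenylcopper reagent 5 (not isolated)
Conditions: CuBr·SMe2, THF/Me2S, −45 °C; 2, −25 °C; then n-PrC≡CLi (from pent-1-yne, n-BuLi), HMPA, 3, −78 → −20 °C; aqueous work-up
Reagents that add atoms: none
Why: Normant syn-carbocupration puts the alkyl group on the internal alkyne carbon and copper on the terminal carbon cis to it, and the mixed alkynyl cuprate opens oxirane with retention at the sp2 carbon, which fixes the Z geometry of the future C11=C12 alkene.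

Step 2
Reactants: 6 (3Z)-6-(1,3-dioxolan-2-yl)-4-methylhex-3-en-1-ol
Product: 7 2-[(3Z)-6-iodo-3-methylhex-3-en-1-yl]-1,3-dioxolane
Conditions: I2, PPh3, imidazole, CH2Cl2, 0 °C → rt
Reagents that add atoms: iodine, II
Why: Appel-type iodination (Garegg–Samuelsson conditions) of a primary alcohol proceeds by SN2 displacement of the alkoxyphosphonium ion, and the imidazole buffer protects the dioxolane.

Step 3
Reactants: 7 2-[(3Z)-6-iodo-3-methylhex-3-en-1-yl]-1,3-dioxolane; 8 triethyl phosphonoacetate (excess)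
Product: 9 ethyl (5Z)-2-(diethoxyphosphoryl)-8-(1,3-dioxolan-2-yl)-6-methyloct-5-enoate
Conditions: NaH, DMF, 0 °C; then 7, 60 °C
Reagents that add atoms: none
Why: SN2 C-alkylation of the sodium phosphonoacetate by a primary iodide is standard, and the excess of 8 should suppress dialkylation.

Step 4
Reactants: 10 6-methylhept-5-en-2-one
Product: 11 6-methylhepta-1,5-dien-2-yl trifluoromethanesulfonate
Conditions: LiN(i-Pr)2, THF, −78 °C; PhNTf2, −78 → 0 °C
Reagents that add atoms: N-phenylbis(trifluoromethanesulfonimide), O=S(=O)(N(c1ccccc1)S(=O)(=O)C(F)(F)F)C(F)(F)F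
Why: Kinetic deprotonation of the methyl ketone at the methyl group by the hindered amide base, then O-triflation of the less substituted lithium enolate, should give the terminal enol triflate.

Step 5
Reactants: 11 6-methylhepta-1,5-dien-2-yl trifluoromethanesulfonate
Product: 12 4,4,5,5-tetramethyl-2-(6-methylhepta-1,5-dien-2-yl)-1,3,2-dioxaborolane
Conditions: bis(pinacolato)diboron, PdCl2(PPh3)2 (cat.), PPh3, KOPh, toluene, 50 °C
Reagents that add atoms: bis(pinacolato)diboron, CC1(C)OB(OC1(C)C)B1OC(C)(C)C(C)(C)O1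
Why: Miyaura borylation (oxidative addition of the alkenyl triflate to zerovalent palladium, transmetalation with the phenoxide-activated diboron, reductive elimination) converts alkenyl triflates into alkenyl pinacol boronates without moving the double bond.

Step 6
Reactants: 12 4,4,5,5-tetramethyl-2-(6-methylhepta-1,5-dien-2-yl)-1,3,2-dioxaborolane
Product: 13 potassium trifluoro(6-methylhepta-1,5-dien-2-yl)borate
Conditions: KHF2 (aq.), MeOH, rt
Reagents that add atoms: potassium hydrogen difluoride, [K+].[F-].F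
Why: Fluoride exchange at boron gives the crystalline, air-stable trifluoroborate, a slow-release alkenyl donor for the rhodium step.

Step 7
Reactants: 13 potassium trifluoro(6-methylhepta-1,5-dien-2-yl)borate; 14 5,6-dihydro-2H-pyran-2-one
Product: 15 (4R)-4-(6-methylhepta-1,5-dien-2-yl)oxan-2-one
Conditions: [Rh(cod)2]BF4 (cat.), (R)-BINAP, toluene/H2O (10:1), 100 °C
Reagents that add atoms: none
Why: Hayashi–Miyaura asymmetric conjugate addition, in which the alkenylrhodium–BINAP species inserts one enantioface of the lactone C=C and the oxa-π-allylrhodium is protonated by water; the (R)-ligand is expected to set the new stereocentre (C4 of the target) as R.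

Step 8
Reactants: 15 (4R)-4-(6-methylhepta-1,5-dien-2-yl)oxan-2-one
Product: 16 (4R)-4-(6-methylhepta-1,5-dien-2-yl)oxan-2-ol (anomer mixture)
Conditions: i-Bu2AlH (1.1 equiv), CH2Cl2, −78 °C; aq. KNaC4H4O6 work-up
Reagents that add atoms: none
Why: Partial reduction of a δ-lactone to the lactol at −78 °C is standard; it unmasks the carbonyl arm (future C3–C2) as an aldehyde while the oxygen arm (future C5 plus the temporary carboxyl carbon) stays an alcohol.

Step 9
Reactants: 16 (4R)-4-(6-methylhepta-1,5-dien-2-yl)oxan-2-ol; 9 ethyl (5Z)-2-(diethoxyphosphoryl)-8-(1,3-dioxolan-2-yl)-6-methyloct-5-enoate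
Product: 17 ethyl (2E,5S)-2-[(3Z)-6-(1,3-dioxolan-2-yl)-4-methylhex-3-en-1-yl]-7-hydroxy-5-(6-methylhepta-1,5-dien-2-yl)hept-2-enoate
Conditions: LiCl, DBU, MeCN, rt
Reagents that add atoms: none
Why: Horner–Wadsworth–Emmons olefination (Masamune–Roush conditions) of the open hydroxy-aldehyde form of the lactol should place the ester trans to the aldehyde-derived chain, which is the C1=C2 geometry of the target; any minor Z isomer would be removed by chromatography.

Step 10
Reactants: 17 ethyl (2E,5S)-2-[(3Z)-6-(1,3-dioxolan-2-yl)-4-methylhex-3-en-1-yl]-7-hydroxy-5-(6-methylhepta-1,5-dien-2-yl)hept-2-enoate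
Product: 18 (3S,5E,9Z)-12-(1,3-dioxolan-2-yl)-6-(ethoxycarbonyl)-10-methyl-3-(6-methylhepta-1,5-dien-2-yl)dodeca-5,9-dienoic acid
Conditions: TEMPO (cat.), PhI(OAc)2, MeCN/H2O (1:1), rt
Reagents that add atoms: water, O
Why: Oxoammonium oxidation in aqueous acetonitrile takes the primary alcohol through the aldehyde hydrate to the acid and should leave alkenes, acetal and enoate untouched.

Step 11
Reactants: 18 (3S,5E,9Z)-12-(1,3-dioxolan-2-yl)-6-(ethoxycarbonyl)-10-methyl-3-(6-methylhepta-1,5-dien-2-yl)dodeca-5,9-dienoic acid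
Product: 19 (3S,5E,9Z)-12-(1,3-dioxolan-2-yl)-6-(hydroxymethyl)-10-methyl-3-(6-methylhepta-1,5-dien-2-yl)dodeca-5,9-dienoic acid
Conditions: i-Bu2AlH (4 equiv), CH2Cl2, −78 → −40 °C; aq. KNaC4H4O6, then pH 4
Reagents that add atoms: none
Why: The first equivalent converts the acid into an aluminium carboxylate that resists hydride at low temperature, so only the conjugated ester should undergo 1,2-reduction to the allylic alcohol, with the alkene geometry kept.

Step 12
Reactants: 19 (3S,5E,9Z)-12-(1,3-dioxolan-2-yl)-6-(hydroxymethyl)-10-methyl-3-(6-methylhepta-1,5-dien-2-yl)dodeca-5,9-dienoic acid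
Product: 21 (3S,5E,9Z)-6-{[tert-butyl(diphenyl)silyl]oxymethyl}-12-(1,3-dioxolan-2-yl)-10-methyl-3-(6-methylhepta-1,5-dien-2-yl)dodeca-5,9-dienoic acid, via bis-silylated silyl ester 20 (not isolated)
Conditions: t-BuPh2SiCl (2.5 equiv), imidazole, DMF, rt; then K2CO3 (cat.), MeOH/H2O, rt; pH 5
Reagents that add atoms: tert-butyl(chloro)diphenylsilane, CC(C)(C)[Si](Cl)(c1ccccc1)c1ccccc1
Why: Silylation protects the primary allylic alcohol for the lactonisation and enolisation steps, and the labile silyl ester formed alongside is cleaved selectively by mild basic methanolysis.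

Step 13
Reactants: 21 (3S,5E,9Z)-6-{[tert-butyl(diphenyl)silyl]oxymethyl}-12-(1,3-dioxolan-2-yl)-10-methyl-3-(6-methylhepta-1,5-dien-2-yl)dodeca-5,9-dienoic acid
Product: 22 (3S,5E,9Z)-6-{[tert-butyl(diphenyl)silyl]oxymethyl}-10-methyl-3-(6-methylhepta-1,5-dien-2-yl)-13-oxotrideca-5,9-dienoic acid
Conditions: PPTS (cat.), acetone/H2O (9:1), 55 °C
Reagents that add atoms: water, O
Why: Acid-catalysed transacetalisation and hydrolysis of the dioxolane releases the aldehyde (C8), and the tert-butyldiphenylsilyl ether should be stable to this mild acid.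

Step 14
Reactants: 22 (3S,5E,9Z)-6-{[tert-butyl(diphenyl)silyl]oxymethyl}-10-methyl-3-(6-methylhepta-1,5-dien-2-yl)-13-oxotrideca-5,9-dienoic acid; 23 isopropenylmagnesium bromide (3 equiv)
Product: 24 (3S,5E,9Z)-6-{[tert-butyl(diphenyl)silyl]oxymethyl}-13-hydroxy-10,14-dimethyl-3-(6-methylhepta-1,5-dien-2-yl)pentadeca-5,9,14-trienoic acid (both C13 epimers of this chain, C8 of the target)
Conditions: THF, −78 → −20 °C; aqueous work-up, pH 4
Reagents that add atoms: none
Why: Grignard 1,2-addition to the aldehyde after the first equivalent has turned the acid into an unreactive magnesium carboxylate; the new carbinol centre is formed unselectively on purpose because both epimers converge in step 16.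

Step 15
Reactants: 24 (3S,5E,9Z)-6-{[tert-butyl(diphenyl)silyl]oxymethyl}-13-hydroxy-10,14-dimethyl-3-(6-methylhepta-1,5-dien-2-yl)pentadeca-5,9,14-trienoic acid
Product: 26 (4S,6E,10Z)-7-{[tert-butyl(diphenyl)silyl]oxymethyl}-11-methyl-4-(6-methylhepta-1,5-dien-2-yl)-14-(prop-1-en-2-yl)-1-oxacyclotetradeca-6,10-dien-2-one (both C14 epimers), via mixed trichlorobenzoic anhydride 25 (not isolated)
Conditions: 2,4,6-Cl3C6H2COCl, Et3N, THF, rt; then slow addition to DMAP, toluene, 80 °C (about 1 mM)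
Reagents that add atoms: none
Why: Yamaguchi macrolactonisation, in which DMAP turns the mixed anhydride into an acylpyridinium that the secondary allylic alcohol captures under high dilution; 14-membered lactones are among the most readily closed macrolides.

Step 16
Reactants: 26 (4S,6E,10Z)-7-{[tert-butyl(diphenyl)silyl]oxymethyl}-11-methyl-4-(6-methylhepta-1,5-dien-2-yl)-14-(prop-1-en-2-yl)-1-oxacyclotetradeca-6,10-dien-2-one
Product: 29 (3E,7Z,11E,14S)-11-{[tert-butyl(diphenyl)silyl]oxymethyl}-3,7-dimethyl-14-(6-methylhepta-1,5-dien-2-yl)cyclotetradeca-3,7,11-triene-1-carboxylic acid (both C1 epimers), via silyl ketene acetal 27 (not isolated), via trimethylsilyl ester 28 (not isolated)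
Conditions: LiN(i-Pr)2, Me3SiCl/Et3N, THF, −78 °C; then toluene, 80 °C; 1 M HCl work-up
Reagents that add atoms: none
Why: LiN(i-Pr)2 and Me3SiCl convert the lactone into its cyclic O-silyl ketene acetal 27, in which C5 and the exocyclic methylene carbon (future C6) are the termini of an allyl vinyl ether, so that on warming a concerted [3,3]-sigmatropic (Ireland–Claisen) shift forms C5–C6, cleaves the C8–O bond and leaves silyl ester 28, which is hydrolysed on work-up. The closest known reaction type is the Ireland–Claisen rearrangement of macrocyclic allylic lactones to carbocyclic acids. The 14-membered carbocycle is closed within the 14-membered lactone through a six-membered chair transition state that the ten-atom tether from C5 to C8 can span, the O–C(=O) link being traded for the C5–C6 bond, so ring size is retained. The only new stereocentre, C5 bearing CO2H, arises by chirality transfer from the carbinol centre and the ketene acetal geometry and does not matter because step 17 erases it, while C4 is untouched. The selectivity needed is E geometry at the new C7=C8 bond, which the pseudo-equatorial C9 chain on the carbinol carbon in the chair should secure (a pseudo-axial chain would clash 1,3-diaxially with the silyloxy-bearing carbon) for both C8 epimers of 26, which therefore converge; enolisation is site-selective because the C5 hydrogens are the only acidic ones once the allylic alcohol is silylated.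

Step 17
Reactants: 29 (3E,7Z,11E,14S)-11-{[tert-butyl(diphenyl)silyl]oxymethyl}-3,7-dimethyl-14-(6-methylhepta-1,5-dien-2-yl)cyclotetradeca-3,7,11-triene-1-carboxylic acid
Product: 31 tert-butyl{[(1E,4R,7E,11Z)-7,11-dimethyl-4-(6-methylhepta-1,5-dien-2-yl)cyclotetradeca-1,7,11-trien-1-yl]methoxy}diphenylsilane, via Barton ester 30 (not isolated)
Conditions: N-hydroxypyridine-2-thione, DCC, DMAP (cat.), CH2Cl2, rt, dark; then t-BuSH (excess), toluene, visible light, rt
Reagents that add atoms: none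
Why: Barton reductive decarboxylation, in which homolysis of the thiohydroxamate ester and loss of CO2 give the secondary C5 radical; this should abstract hydrogen from the thiol faster than any 6-exo or transannular cyclisation, removing the temporary carboxyl and its stereocentre without touching the alkenes.

Step 18
Reactants: 31 tert-butyl{[(1E,4R,7E,11Z)-7,11-dimethyl-4-(6-methylhepta-1,5-dien-2-yl)cyclotetradeca-1,7,11-trien-1-yl]methoxy}diphenylsilane
Product: 32 [(1E,4R,7E,11Z)-7,11-dimethyl-4-(6-methylhepta-1,5-dien-2-yl)cyclotetradeca-1,7,11-trien-1-yl]methanol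
Conditions: n-Bu4NF, THF, rt
Reagents that add atoms: none
Why: Fluoride cleaves the Si–O bond of the silyl ether, driven by the strong Si–F bond, and releases the primary allylic alcohol of the target.

## Compound list

1 | [2-(1,3-dioxolan-2-yl)ethyl]magnesium bromide | Br[Mg]CCC1OCCO1 | starting material
2 | propyne | CC#C | starting material
3 | oxirane | C1CO1 | starting material
4 | [2-(1,3-dioxolan-2-yl)ethyl]copper (formed in situ) | [Cu]CCC1OCCO1 | intermediate
5 | [(1Z)-4-(1,3-dioxolan-2-yl)-2-methylbut-1-en-1-yl]copper (formed in situ) | [Cu]/C=C(/C)CCC1OCCO1 | intermediate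
6 | (3Z)-6-(1,3-dioxolan-2-yl)-4-methylhex-3-en-1-ol | OCC/C=C(/C)CCC1OCCO1 | intermediate
7 | 2-[(3Z)-6-iodo-3-methylhex-3-en-1-yl]-1,3-dioxolane | ICC/C=C(/C)CCC1OCCO1 | intermediate
8 | triethyl phosphonoacetate | CCOC(=O)CP(=O)(OCC)OCC | starting material
9 | ethyl (5Z)-2-(diethoxyphosphoryl)-8-(1,3-dioxolan-2-yl)-6-methyloct-5-enoate | CCOC(=O)C(CC/C=C(/C)CCC1OCCO1)P(=O)(OCC)OCC | intermediate
10 | 6-methylhept-5-en-2-one | CC(=O)CCC=C(C)C | starting material
11 | 6-methylhepta-1,5-dien-2-yl trifluoromethanesulfonate | C=C(OS(=O)(=O)C(F)(F)F)CCC=C(C)C | intermediate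
12 | 4,4,5,5-tetramethyl-2-(6-methylhepta-1,5-dien-2-yl)-1,3,2-dioxaborolane | C=C(B1OC(C)(C)C(C)(C)O1)CCC=C(C)C | intermediate
13 | potassium trifluoro(6-methylhepta-1,5-dien-2-yl)borate | C=C([B-](F)(F)F)CCC=C(C)C.[K+] | intermediate
14 | 5,6-dihydro-2H-pyran-2-one | O=C1C=CCCO1 | starting material
15 | (4R)-4-(6-methylhepta-1,5-dien-2-yl)oxan-2-one | O=C1C[C@H](C(=C)CCC=C(C)C)CCO1 | intermediate
16 | (4R)-4-(6-methylhepta-1,5-dien-2-yl)oxan-2-ol (anomers) | OC1C[C@H](C(=C)CCC=C(C)C)CCO1 | intermediate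
17 | ethyl (2E,5S)-2-[(3Z)-6-(1,3-dioxolan-2-yl)-4-methylhex-3-en-1-yl]-7-hydroxy-5-(6-methylhepta-1,5-dien-2-yl)hept-2-enoate | OCC[C@@H](C(=C)CCC=C(C)C)C/C=C(/C(=O)OCC)CC/C=C(/C)CCC1OCCO1 | intermediate
18 | (3S,5E,9Z)-12-(1,3-dioxolan-2-yl)-6-(ethoxycarbonyl)-10-methyl-3-(6-methylhepta-1,5-dien-2-yl)dodeca-5,9-dienoic acid | OC(=O)C[C@@H](C(=C)CCC=C(C)C)C/C=C(/C(=O)OCC)CC/C=C(/C)CCC1OCCO1 | intermediate
19 | (3S,5E,9Z)-12-(1,3-dioxolan-2-yl)-6-(hydroxymethyl)-10-methyl-3-(6-methylhepta-1,5-dien-2-yl)dodeca-5,9-dienoic acid | OC(=O)C[C@@H](C(=C)CCC=C(C)C)C/C=C(/CO)CC/C=C(/C)CCC1OCCO1 | intermediate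
20 | tert-butyldiphenylsilyl ester of 21 (formed in situ) | O=C(O[Si](c1ccccc1)(c1ccccc1)C(C)(C)C)C[C@@H](C(=C)CCC=C(C)C)C/C=C(/CO[Si](c1ccccc1)(c1ccccc1)C(C)(C)C)CC/C=C(/C)CCC1OCCO1 | intermediate
21 | (3S,5E,9Z)-6-{[tert-butyl(diphenyl)silyl]oxymethyl}-12-(1,3-dioxolan-2-yl)-10-methyl-3-(6-methylhepta-1,5-dien-2-yl)dodeca-5,9-dienoic acid | OC(=O)C[C@@H](C(=C)CCC=C(C)C)C/C=C(/CO[Si](c1ccccc1)(c1ccccc1)C(C)(C)C)CC/C=C(/C)CCC1OCCO1 | intermediate
22 | (3S,5E,9Z)-6-{[tert-butyl(diphenyl)silyl]oxymethyl}-10-methyl-3-(6-methylhepta-1,5-dien-2-yl)-13-oxotrideca-5,9-dienoic acid | OC(=O)C[C@@H](C(=C)CCC=C(C)C)C/C=C(/CO[Si](c1ccccc1)(c1ccccc1)C(C)(C)C)CC/C=C(/C)CCC=O | intermediate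
23 | isopropenylmagnesium bromide | CC(=C)[Mg]Br | starting material
24 | (3S,5E,9Z)-6-{[tert-butyl(diphenyl)silyl]oxymethyl}-13-hydroxy-10,14-dimethyl-3-(6-methylhepta-1,5-dien-2-yl)pentadeca-5,9,14-trienoic acid (both C13 epimers) | OC(=O)C[C@@H](C(=C)CCC=C(C)C)C/C=C(/CO[Si](c1ccccc1)(c1ccccc1)C(C)(C)C)CC/C=C(/C)CCC(O)C(C)=C | intermediate
25 | mixed anhydride of 24 and 2,4,6-trichlorobenzoic acid (formed in situ) | O=C(OC(=O)c1c(Cl)cc(Cl)cc1Cl)C[C@@H](C(=C)CCC=C(C)C)C/C=C(/CO[Si](c1ccccc1)(c1ccccc1)C(C)(C)C)CC/C=C(/C)CCC(O)C(C)=C | intermediate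
26 | (4S,6E,10Z)-7-{[tert-butyl(diphenyl)silyl]oxymethyl}-11-methyl-4-(6-methylhepta-1,5-dien-2-yl)-14-(prop-1-en-2-yl)-1-oxacyclotetradeca-6,10-dien-2-one (both C14 epimers) | O=C1C[C@@H](C(=C)CCC=C(C)C)C/C=C(/CO[Si](c2ccccc2)(c2ccccc2)C(C)(C)C)CC/C=C(/C)CCC(C(C)=C)O1 | intermediate
27 | cyclic O-trimethylsilyl ketene acetal of 26 (formed in situ; ketene acetal geometry not defined) | C[Si](C)(C)OC1=C[C@@H](C(=C)CCC=C(C)C)C/C=C(/CO[Si](c2ccccc2)(c2ccccc2)C(C)(C)C)CC/C=C(/C)CCC(C(C)=C)O1 | intermediate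
28 | trimethylsilyl ester of 29 (formed in situ) | C=C(CCC=C(C)C)[C@H]1C/C=C(/CO[Si](c2ccccc2)(c2ccccc2)C(C)(C)C)CC/C=C(/C)CC/C=C(\C)CC1C(=O)O[Si](C)(C)C | intermediate
29 | (3E,7Z,11E,14S)-11-{[tert-butyl(diphenyl)silyl]oxymethyl}-3,7-dimethyl-14-(6-methylhepta-1,5-dien-2-yl)cyclotetradeca-3,7,11-triene-1-carboxylic acid (both C1 epimers) | C=C(CCC=C(C)C)[C@H]1C/C=C(/CO[Si](c2ccccc2)(c2ccccc2)C(C)(C)C)CC/C=C(/C)CC/C=C(\C)CC1C(=O)O | intermediate
30 | 2-thioxopyridin-1(2H)-yl ester of 29 (Barton ester, formed in situ) | C=C(CCC=C(C)C)[C@H]1C/C=C(/CO[Si](c2ccccc2)(c2ccccc2)C(C)(C)C)CC/C=C(/C)CC/C=C(\C)CC1C(=O)ON3C=CC=CC3=S | intermediate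
31 | tert-butyl{[(1E,4R,7E,11Z)-7,11-dimethyl-4-(6-methylhepta-1,5-dien-2-yl)cyclotetradeca-1,7,11-trien-1-yl]methoxy}diphenylsilane | C=C(CCC=C(C)C)[C@H]1C/C=C(/CO[Si](c2ccccc2)(c2ccccc2)C(C)(C)C)CC/C=C(/C)CC/C=C(\C)CC1 | intermediate
32 | [(1E,4R,7E,11Z)-7,11-dimethyl-4-(6-methylhepta-1,5-dien-2-yl)cyclotetradeca-1,7,11-trien-1-yl]methanol | C=C(CCC=C(C)C)[C@H]1C/C=C(/CO)CC/C=C(/C)CC/C=C(\C)CC1 | target

## Step count and risks

Total step count: 18. Longest linear sequence: 15 steps (steps 4 to 18, from 10).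

Steps most likely to fail:

1. Step 16 (key step). What may go wrong: fragmentation of the lactone enolate (β-elimination to a ketene and the allylic alkoxide) before silylation, or a boat pathway with a pseudo-axial chain that erodes the E selectivity. The fallback sets out from 24 and comes back at 29, closing the same C5–C6 bond anionically. Esterification of 24 (Me3SiCHN2, MeOH/toluene) would give methyl ester F1. SOCl2 in Et2O (internal-return SNi′ chlorination with allylic transposition) would turn the isopropenyl carbinol into primary E-allylic chloride F2. Slow addition of F2 to KN(SiMe3)2 in THF (−78 → 0 °C, about 1 mM) should close the ring by intramolecular ester-enolate C-allylation to macrocyclic methyl ester F3. LiOH in THF/MeOH/H2O would then give acid 29.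

2. Step 7. What may go wrong: protodeboronation of the α-substituted alkenylboron outrunning insertion into the weakly activated lactone, or poor enantioface selection. The fallback sets out from 10 and comes back at 15, using auxiliary-controlled copper chemistry. Ketone 10 would be condensed with 2,4,6-triisopropylbenzenesulfonyl hydrazide to sulfonylhydrazone F4. A Shapiro reaction (n-BuLi, 2 equiv, THF, −78 → 0 °C) would give alkenyllithium F5. F5 would be transmetalated (MgBr2·OEt2, then CuBr·SMe2, THF/Me2S, −40 °C) and added to enoyl imide F6, itself to be made from commercial 3-[tert-butyl(dimethyl)silyl]oxypropanal and diethyl {2-oxo-2-[(4S)-2-oxo-4-phenyl-1,3-oxazolidin-3-yl]ethyl}phosphonate (LiCl, i-Pr2NEt, MeCN). Attack on the chelated s-cis imide from the face opposite the phenyl group should give adduct F7. HF·pyridine would remove the silyl group to give hydroxy imide F8, which should lactonise (i-Pr2NEt, CH2Cl2) with release of the auxiliary to give 15.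

3. Step 11. What may go wrong: loss of chemoselectivity, by over-reduction of the aluminium carboxylate or incomplete reduction of the hindered enoate. The fallback sets out from 17 and comes back at 21, differentiating the two oxygens by protecting groups. Et3SiCl and imidazole would convert 17 into triethylsilyl ether F9. i-Bu2AlH (CH2Cl2, −78 °C) would reduce the ester to allylic alcohol F10. t-BuPh2SiCl and imidazole would give bis-silyl ether F11. HF·pyridine in THF/pyridine at 0 °C would remove only the triethylsilyl group to give primary alcohol F12. TEMPO/PhI(OAc)2 in MeCN/H2O would then oxidise F12 to acid 21.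

## Further compounds

F1 | step 16 | methyl (3S,5E,9Z)-6-{[tert-butyl(diphenyl)silyl]oxymethyl}-13-hydroxy-10,14-dimethyl-3-(6-methylhepta-1,5-dien-2-yl)pentadeca-5,9,14-trienoate | COC(=O)C[C@@H](C(=C)CCC=C(C)C)C/C=C(/CO[Si](c1ccccc1)(c1ccccc1)C(C)(C)C)CC/C=C(/C)CCC(O)C(C)=C
F2 | step 16 | methyl (3S,5E,9Z,13E)-6-{[tert-butyl(diphenyl)silyl]oxymethyl}-15-chloro-10,14-dimethyl-3-(6-methylhepta-1,5-dien-2-yl)pentadeca-5,9,13-trienoate | COC(=O)C[C@@H](C(=C)CCC=C(C)C)C/C=C(/CO[Si](c1ccccc1)(c1ccccc1)C(C)(C)C)CC/C=C(/C)CC/C=C(\C)CCl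
F3 | step 16 | methyl (3E,7Z,11E,14S)-11-{[tert-butyl(diphenyl)silyl]oxymethyl}-3,7-dimethyl-14-(6-methylhepta-1,5-dien-2-yl)cyclotetradeca-3,7,11-triene-1-carboxylate | C=C(CCC=C(C)C)[C@H]1C/C=C(/CO[Si](c2ccccc2)(c2ccccc2)C(C)(C)C)CC/C=C(/C)CC/C=C(\C)CC1C(=O)OC
F4 | step 7 | N'-(6-methylhept-5-en-2-ylidene)-2,4,6-tri(propan-2-yl)benzenesulfonohydrazide | CC(CCC=C(C)C)=NNS(=O)(=O)c1c(C(C)C)cc(C(C)C)cc1C(C)C
F5 | step 7 | (6-methylhepta-1,5-dien-2-yl)lithium | [Li]C(=C)CCC=C(C)C
F6 | step 7 | (4S)-3-[(2E)-5-{[tert-butyl(dimethyl)silyl]oxy}pent-2-enoyl]-4-phenyl-1,3-oxazolidin-2-one | O=C(/C=C/CCO[Si](C)(C)C(C)(C)C)N1[C@@H](c2ccccc2)COC1=O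
F7 | step 7 | (4S)-3-[(3R)-3-(2-{[tert-butyl(dimethyl)silyl]oxy}ethyl)-8-methyl-4-methylidenenon-7-enoyl]-4-phenyl-1,3-oxazolidin-2-one | O=C(C[C@H](C(=C)CCC=C(C)C)CCO[Si](C)(C)C(C)(C)C)N1[C@@H](c2ccccc2)COC1=O
F8 | step 7 | (4S)-3-[(3R)-3-(2-hydroxyethyl)-8-methyl-4-methylidenenon-7-enoyl]-4-phenyl-1,3-oxazolidin-2-one | O=C(C[C@H](C(=C)CCC=C(C)C)CCO)N1[C@@H](c2ccccc2)COC1=O
F9 | step 11 | ethyl (2E,5S)-2-[(3Z)-6-(1,3-dioxolan-2-yl)-4-methylhex-3-en-1-yl]-5-(6-methylhepta-1,5-dien-2-yl)-7-[(triethylsilyl)oxy]hept-2-enoate | CC[Si](CC)(CC)OCC[C@@H](C(=C)CCC=C(C)C)C/C=C(/C(=O)OCC)CC/C=C(/C)CCC1OCCO1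
F10 | step 11 | (2E,5S)-2-[(3Z)-6-(1,3-dioxolan-2-yl)-4-methylhex-3-en-1-yl]-5-(6-methylhepta-1,5-dien-2-yl)-7-[(triethylsilyl)oxy]hept-2-en-1-ol | CC[Si](CC)(CC)OCC[C@@H](C(=C)CCC=C(C)C)C/C=C(/CO)CC/C=C(/C)CCC1OCCO1
F11 | step 11 | 1-O-tert-butyldiphenylsilyl 7-O-triethylsilyl bis-ether of (2E,5S)-2-[(3Z)-6-(1,3-dioxolan-2-yl)-4-methylhex-3-en-1-yl]-5-(6-methylhepta-1,5-dien-2-yl)hept-2-ene-1,7-diol | CC[Si](CC)(CC)OCC[C@@H](C(=C)CCC=C(C)C)C/C=C(/CO[Si](c1ccccc1)(c1ccccc1)C(C)(C)C)CC/C=C(/C)CCC1OCCO1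
F12 | step 11 | (3S,5E,9Z)-6-{[tert-butyl(diphenyl)silyl]oxymethyl}-12-(1,3-dioxolan-2-yl)-10-methyl-3-(6-methylhepta-1,5-dien-2-yl)dodeca-5,9-dien-1-ol | OCC[C@@H](C(=C)CCC=C(C)C)C/C=C(/CO[Si](c1ccccc1)(c1ccccc1)C(C)(C)C)CC/C=C(/C)CCC1OCCO1
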